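**Assumptions.** The target is drawn as the neutral aryl hydrogen sulfate; it should be isolated as its inner salt (N4 ammonium, sulfate), which is the same compound. Compound 21 is drawn in the same neutral form, although it should be handled as its pyridinium salt. Amine 8 is used as the free base.

## The problem

The target is a 24-membered bis-lactam in which spermidine is acylated at N1 and N8 by two (E)-cinnamoyl units whose arenes are joined by a diaryl ether. Ring A is 1,3,4-trisubstituted and carries the N8 cinnamoyl arm at C1, the ether oxygen at C3 and the sulfate at C4. Ring B is a para-phenylene with the ether oxygen para to the N1 cinnamoyl arm. There is no stereocentre, so stereochemistry is limited to the two E alkenes and no element of the substrate has to control another. The real difficulties are the large ring, the orientation of the unsymmetrical triamine (the two primary amines of spermidine are nearly equivalent), and the choice of compatible protecting groups. The aryl sulfate monoester is acid-labile and very polar, so it has to come late. N4 has to be masked while the phenol is sulfated and must then be released without acid. The two cinnamamides rule out hydrogenation and soft nucleophiles once they are in place. The enabling feature is that Cβ of the ring B cinnamamide sits para to the ether oxygen. As an aldehyde carbon it activates 4-fluorobenzaldehyde for the SNAr that builds the diaryl ether, and it then serves as the electrophile for an olefination with a phosphonoacetamide on N1 that closes the ring.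

## Retrosynthesis

**End game, 22 back to 19.** The O–S bond of the sulfate, the N4–H bond and the phenol O–H are traced back to macrocycle 19, which carries a Teoc carbamate on N4 and an allyl ether on the ring A phenol. Sulfation of phenol 20 to give 21 requires N4 to be a carbamate, since a free secondary amine would be sulfamoylated. The last step must spare the sulfate, which speaks for fluoride cleavage of Teoc. An allyl ether is preferred to an acetal-type phenol protecting group because Teoc is itself acid-sensitive. Allyl (removed with zerovalent palladium) and Teoc (removed with fluoride) are fully orthogonal, and the allyl ether survives carbonate at 100 °C, hydroxide and DBU.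

**Ring closure, 19 back to 18.** The Cα=Cβ bond of the ring B cinnamamide is cut to give the acyclic phosphonoacetamide aldehyde 18. Closing at either amide would need a seco amino acid with both cinnamoyl units already built and a further orthogonal nitrogen protecting group. Closing at the diaryl ether would need an SNAr on a weakly activated cinnamamide arene inside a macrocycle. The olefination cut gives a precursor with exactly one aldehyde and one acidic CH2. The forward reaction has to deliver E geometry and ring closure in preference to oligomers.

**Fragment union, 18 back to 7 and 16.** The N8–C(=O) amide is cut to acid 7, which carries the aldehyde, and amine 16, which carries the phosphonate and the Teoc group. This is convergent, and the aldehyde meets a free amine only here. Acylation through the pre-formed active ester 17 is irreversible, whereas imine formation is reversible. The reverse order, amide first and N1 unmasked afterwards, would leave a primary amine and an aldehyde in one molecule.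

**Acid fragment, 7 back to 1, 3 and 5.** Acid 7 comes from ester 6 by saponification. The diaryl ether C–O bond of 6 is cut at ring B to phenol 4 and 4-fluorobenzaldehyde 5, whose formyl group activates the fluoride. The ring A aldehyde must already be an acrylate at this point, otherwise two aldehydes would be undifferentiated. Cinnamate 4 comes from aldehyde 2 and ylide 3 by Wittig olefination. Aldehyde 2 comes from 3,4-dihydroxybenzaldehyde 1 by alkylation of the more acidic 4-OH.

**Amine fragment, 16 back to 8, 9 and 13.** Amine 16 arises from Cbz carbamate 15 by hydrogenolysis, which is safe because no alkene is present yet. Compound 15 comes from amine 12 and diethylphosphonoacetic acid 13. Starting from the parent triamine would require telling its two primary amines apart. Instead the chain is assembled so that the termini differ by construction: mono-Cbz putrescine 8 adds to acrylonitrile 9 to give 10, the only basic nitrogen (N4) is capped as Teoc in 11, and reduction of the nitrile reveals N1 in 12.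

## Roads not taken

**Alternative 1: Zip transamidation of a 20-membered lactam.** The cut is the C(=O)–N1 bond. In the forward sense, the pendant 3-aminopropyl amine of the 20-membered N4-acyl lactam A1 would attack the ring B cinnamoyl carbonyl through a six-membered tetrahedral intermediate, release N4 and give the 24-membered macrocycle A2.
- Merits: the ring expansion is intramolecular and needs no high dilution, it is driven by the change from a tertiary to a secondary amide, and it places the acyl group on N1 without ambiguity.
- Weak points: A1 is itself a 20-membered macrolactam, so a macrocyclisation is moved, not avoided. Building A1 still needs N1, N4 and N8 to be addressed separately. The strongly basic conditions usual for such transamidations expose two cinnamoyl acceptors to aza-Michael addition by the free amine. A2 has a free N4 that must be protected again before sulfation.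
- Comparison: the expansion step is better than the chosen ring closure in its independence of concentration. The chosen plan sets against this a direct closure of the final ring from an acyclic precursor, no reprotection, and at least two fewer steps.

**Alternative 2: Fukuyama–Mitsunobu closure at N4.** The cut is the N4–CH2 bond of the four-carbon chain. The seco compound A3 carries a 2-nitrobenzenesulfonamide on the three-carbon arm and a 4-hydroxybutyl amide on the ring A arm. An intramolecular Mitsunobu alkylation would give the N4-nosyl macrocycle A4.
- Merits: the nosyl group both activates and protects N4, both cinnamamides are made by ordinary amide couplings, and Mitsunobu alkylation of nosyl amides is a well-tried way to close polyamine macrocycles. As a ring closure it is at least as reliable as an olefination.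
- Weak points: A3 needs a diaryl ether carrying two different cinnamoyl acid termini that are amidated in turn, which costs orthogonal esters and extra steps. The closure produces stoichiometric phosphine oxide and hydrazide in a large volume. The nosyl group is later removed with a thiolate in the presence of two cinnamamides, where conjugate addition can compete.
- Comparison: the chosen plan forms one of the two alkenes in the ring-closing step and therefore needs only one cinnamate to be made beforehand. Its protecting groups come off with zerovalent palladium and fluoride, neither of which attacks the enamides.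

**Alternative 3: Biomimetic oxidative phenol coupling.** The cut is the diaryl ether C–O bond. One-electron oxidation of both phenols of the bis(4-hydroxycinnamoyl) triamine A5 would join the ring B oxygen to C3 of ring A and give the macrocyclic phenol A6, which has the same structure as 20.
- Merits: this is by far the shortest road. A5 needs no differentiation of N1 and N8 because both carry the same acyl group, and A6 already has the free phenol for sulfation. In step count the chosen plan cannot match it.
- Weak points: phenoxyl radicals of 4-hydroxycinnamoyl units couple mainly through Cβ and through ortho carbon, so C–O coupling is a minor pathway. Even C–O coupling can occur in two senses, N1-arm oxygen to N8-arm ring or the reverse, which gives two isomeric macrocycles. Overoxidation and oligomers are expected.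
- Comparison: the chosen plan is longer but fixes the regiochemistry of the ether by SNAr and the orientation of the triamine by construction, so each step has a predictable outcome.

Key step: step 11

## Route

**Step 1**
Reactants: 1 3,4-dihydroxybenzaldehyde
Product: 2 4-(allyloxy)-3-hydroxybenzaldehyde
Conditions: allyl bromide, NaHCO3, NaI (cat.), DMF, 40 °C
Reagents that add atoms: allyl bromide, C=CCBr
Why: The 4-OH, para to the formyl group, is the more acidic phenol, so the weak base forms only that phenoxide and Williamson etherification should occur at O4; this regioselective mono-alkylation is established for this aldehyde.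

**Step 2**
Reactants: 2 4-(allyloxy)-3-hydroxybenzaldehyde; 3 methyl (triphenylphosphoranylidene)acetate
Product: 4 methyl (E)-3-[4-(allyloxy)-3-hydroxyphenyl]prop-2-enoate
Conditions: toluene, 90 °C
Reagents that add atoms: none
Why: Wittig olefination with a stabilised ylide tolerates the free phenol and should give the E cinnamate, because oxaphosphetane formation is reversible for such ylides.

**Step 3**
Reactants: 4 methyl (E)-3-[4-(allyloxy)-3-hydroxyphenyl]prop-2-enoate; 5 4-fluorobenzaldehyde
Product: 6 methyl (E)-3-[4-(allyloxy)-3-(4-formylphenoxy)phenyl]prop-2-enoate
Conditions: K2CO3, DMF, 100 °C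
Reagents that add atoms: none
Why: Nucleophilic aromatic substitution: the para formyl group stabilises the Meisenheimer adduct, so the phenoxide should displace fluoride; the acrylate, the allyl ether and the non-enolisable aldehyde are stable to carbonate.

**Step 4**
Reactants: 6 methyl (E)-3-[4-(allyloxy)-3-(4-formylphenoxy)phenyl]prop-2-enoate
Product: 7 (E)-3-[4-(allyloxy)-3-(4-formylphenoxy)phenyl]prop-2-enoic acid
Conditions: LiOH·H2O, THF/MeOH/H2O, rt; then 1 M HCl to pH 3
Reagents that add atoms: lithium hydroxide, [Li+].[OH-]
Why: Ester saponification; the aryl aldehyde has no α-hydrogen and should survive dilute hydroxide at room temperature, and the allyl ether and diaryl ether are inert.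

**Step 5**
Reactants: 8 benzyl (4-aminobutyl)carbamate; 9 acrylonitrile
Product: 10 benzyl {4-[(2-cyanoethyl)amino]butyl}carbamate
Conditions: MeOH, 0 °C to rt
Reagents that add atoms: none
Why: Aza-Michael addition; with about one equivalent of acrylonitrile the primary amine should add once, since the secondary amine formed is more hindered and reacts more slowly.

**Step 6**
Reactants: 10 benzyl {4-[(2-cyanoethyl)amino]butyl}carbamate
Product: 11 benzyl {4-[(2-cyanoethyl){[2-(trimethylsilyl)ethoxy]carbonyl}amino]butyl}carbamate
Conditions: Teoc-OSu, Et3N, CH2Cl2, rt
Reagents that add atoms: 2,5-dioxopyrrolidin-1-yl 2-(trimethylsilyl)ethyl carbonate (Teoc-OSu), C[Si](C)(C)CCOC(=O)ON1C(=O)CCC1=O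
Why: Carbamate formation at the only basic nitrogen (the future N4); the Cbz nitrogen is not nucleophilic.

**Step 7**
Reactants: 11 benzyl {4-[(2-cyanoethyl){[2-(trimethylsilyl)ethoxy]carbonyl}amino]butyl}carbamate
Product: 12 benzyl {4-[(3-aminopropyl){[2-(trimethylsilyl)ethoxy]carbonyl}amino]butyl}carbamate
Conditions: H2 (3 atm), Raney Ni, NH3 in MeOH, rt
Reagents that add atoms: none
Why: Catalytic hydrogenation of the nitrile to the primary amine; ammonia suppresses secondary amine formation, and nickel is a poor catalyst for benzyl carbamate hydrogenolysis, so Cbz and Teoc should remain.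

**Step 8**
Reactants: 12 benzyl {4-[(3-aminopropyl){[2-(trimethylsilyl)ethoxy]carbonyl}amino]butyl}carbamate; 13 diethylphosphonoacetic acid
Product: 15 benzyl {4-[(3-{[(diethoxyphosphoryl)acetyl]amino}propyl){[2-(trimethylsilyl)ethoxy]carbonyl}amino]butyl}carbamate, via benzotriazolyl ester 14 (not isolated)
Conditions: EDC·HCl, HOBt, i-Pr2NEt, CH2Cl2, 0 °C to rt
Reagents that add atoms: 1-hydroxybenzotriazole, On1nnc2ccccc12 (atoms kept only in intermediate 14)
Why: Carbodiimide amide coupling through the active ester; the N1 amine is the only nucleophile, and without a metal salt the phosphonate CH2 is not deprotonated.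

**Step 9**
Reactants: 15 benzyl {4-[(3-{[(diethoxyphosphoryl)acetyl]amino}propyl){[2-(trimethylsilyl)ethoxy]carbonyl}amino]butyl}carbamate
Product: 16 2-(trimethylsilyl)ethyl (4-aminobutyl)(3-{[(diethoxyphosphoryl)acetyl]amino}propyl)carbamate
Conditions: H2 (1 atm), 10% Pd/C, MeOH, rt
Reagents that add atoms: none
Why: Hydrogenolysis of the benzyl carbamate and loss of CO2 frees N8; no alkene is present at this stage, and the Teoc carbamate and phosphonate are inert to hydrogenation.

**Step 10**
Reactants: 7 (E)-3-[4-(allyloxy)-3-(4-formylphenoxy)phenyl]prop-2-enoic acid; 16 2-(trimethylsilyl)ethyl (4-aminobutyl)(3-{[(diethoxyphosphoryl)acetyl]amino}propyl)carbamate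
Product: 18 seco-aldehyde 2-(trimethylsilyl)ethyl [4-({(E)-3-[4-(allyloxy)-3-(4-formylphenoxy)phenyl]prop-2-enoyl}amino)butyl](3-{[(diethoxyphosphoryl)acetyl]amino}propyl)carbamate, via benzotriazolyl ester 17 (not isolated)
Conditions: 7, EDC·HCl, HOBt, CH2Cl2/DMF, 0 °C, 30 min; then 16, i-Pr2NEt (1 equiv), 0 °C to rt
Reagents that add atoms: 1-hydroxybenzotriazole, On1nnc2ccccc12 (atoms kept only in intermediate 17)
Why: Amide coupling through a pre-formed active ester; acylation of the primary amine is fast and irreversible, whereas any imine with the aryl aldehyde forms reversibly and is hydrolysed at aqueous work-up. No lithium salt is present, so the phosphonoacetamide does not olefinate.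

**Step 11**
Reactants: 18 seco-aldehyde
Product: 19 N4-Teoc, O-allyl 24-membered macrocycle with two E cinnamamides (ring B cinnamoyl on N1, ring A cinnamoyl on N8)
Conditions: LiCl, DBU, MeCN, rt; 18 added by syringe pump over 12 h to about 1 mM final concentration
Reagents that add atoms: none
Why: LiCl chelates the phosphoryl and amide carbonyl oxygens of the phosphonoacetamide, which makes the CH2 acidic enough for DBU to deprotonate; this is a Horner–Wadsworth–Emmons olefination under the LiCl/amine (Masamune–Roush) conditions, and the closest known reaction type is its macrocyclising use for macrolactones and macrolactams. The lithium-bound carbanion adds reversibly to the ring B aldehyde in a 24-exo-trig closure, and the adducts equilibrate before the anti adduct collapses through the trans oxaphosphetane by syn elimination to the enamide and diethyl phosphate. No stereocentre is formed; the only stereochemical demand is E geometry, which the reversible addition of a stabilised phosphonate anion and the conjugation of the new alkene with ring B should secure. The step also needs ring closure in preference to intermolecular olefination, which slow addition into dilute LiCl/DBU provides; the two trans secondary amides, the E cinnamamide on ring A and the bent diaryl ether limit the freedom of the chain. Chemoselectivity is built in: 18 has one aldehyde, which cannot enolise, and one acidic CH2, and DBU at room temperature should leave the allyl ether, the Teoc carbamate and the amides untouched.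

**Step 12**
Reactants: 19 N4-Teoc, O-allyl macrocycle
Product: 20 N4-Teoc macrocyclic phenol (free 4-OH on ring A)
Conditions: Pd(PPh3)4 (cat.), morpholine, THF, rt
Reagents that add atoms: none
Why: Tsuji–Trost deallylation; zerovalent palladium ionises the aryl allyl ether to a π-allyl complex and the phenoxide, and morpholine traps the allyl group. The Teoc carbamate and the cinnamamides do not react.

**Step 13**
Reactants: 20 N4-Teoc macrocyclic phenol
Product: 21 N4-Teoc macrocyclic aryl hydrogen sulfate
Conditions: SO3·pyridine, pyridine, rt; isolated as the pyridinium salt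
Reagents that add atoms: sulfur trioxide–pyridine complex, O=S(=O)([O-])[n+]1ccccc1
Why: O-sulfation of a phenol with an amine–SO3 complex; the secondary amides and the carbamate are not sulfated under these conditions, and N4 is protected.

**Step 14**
Reactants: 21 N4-Teoc macrocyclic aryl hydrogen sulfate
Product: 22 target compound CID124202369
Conditions: Bu4NF (excess), THF, rt; AcOH quench; C18 reverse-phase chromatography (H2O/MeCN)
Reagents that add atoms: none
Why: Fluoride attack at silicon triggers β-elimination of the 2-(trimethylsilyl)ethyl carbamate, which releases ethylene, CO2 and the secondary amine under non-acidic conditions that the aryl sulfate monoanion should tolerate.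

## Compound list

1 | 3,4-dihydroxybenzaldehyde | O=Cc1ccc(O)c(O)c1 | starting material
2 | 4-(allyloxy)-3-hydroxybenzaldehyde | O=Cc1ccc(OCC=C)c(O)c1 | intermediate
3 | methyl (triphenylphosphoranylidene)acetate | COC(=O)C=P(c1ccccc1)(c1ccccc1)c1ccccc1 | starting material
4 | methyl (E)-3-[4-(allyloxy)-3-hydroxyphenyl]prop-2-enoate | COC(=O)/C=C/c1ccc(OCC=C)c(O)c1 | intermediate
5 | 4-fluorobenzaldehyde | O=Cc1ccc(F)cc1 | starting material
6 | methyl (E)-3-[4-(allyloxy)-3-(4-formylphenoxy)phenyl]prop-2-enoate | COC(=O)/C=C/c1ccc(OCC=C)c(Oc2ccc(C=O)cc2)c1 | intermediate
7 | (E)-3-[4-(allyloxy)-3-(4-formylphenoxy)phenyl]prop-2-enoic acid | OC(=O)/C=C/c1ccc(OCC=C)c(Oc2ccc(C=O)cc2)c1 | intermediate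
8 | benzyl (4-aminobutyl)carbamate | NCCCCNC(=O)OCc1ccccc1 | starting material
9 | acrylonitrile | C=CC#N | starting material
10 | benzyl {4-[(2-cyanoethyl)amino]butyl}carbamate | N#CCCNCCCCNC(=O)OCc1ccccc1 | intermediate
11 | benzyl {4-[(2-cyanoethyl){[2-(trimethylsilyl)ethoxy]carbonyl}amino]butyl}carbamate | N#CCCN(C(=O)OCC[Si](C)(C)C)CCCCNC(=O)OCc1ccccc1 | intermediate
12 | benzyl {4-[(3-aminopropyl){[2-(trimethylsilyl)ethoxy]carbonyl}amino]butyl}carbamate | NCCCN(C(=O)OCC[Si](C)(C)C)CCCCNC(=O)OCc1ccccc1 | intermediate
13 | diethylphosphonoacetic acid | CCOP(=O)(CC(=O)O)OCC | starting material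
14 | 1H-benzotriazol-1-yl (diethoxyphosphoryl)acetate | CCOP(=O)(OCC)CC(=O)On1nnc2ccccc12 | intermediate (not isolated)
15 | benzyl {4-[(3-{[(diethoxyphosphoryl)acetyl]amino}propyl){[2-(trimethylsilyl)ethoxy]carbonyl}amino]butyl}carbamate | CCOP(=O)(OCC)CC(=O)NCCCN(C(=O)OCC[Si](C)(C)C)CCCCNC(=O)OCc1ccccc1 | intermediate
16 | 2-(trimethylsilyl)ethyl (4-aminobutyl)(3-{[(diethoxyphosphoryl)acetyl]amino}propyl)carbamate | CCOP(=O)(OCC)CC(=O)NCCCN(C(=O)OCC[Si](C)(C)C)CCCCN | intermediate
17 | 1H-benzotriazol-1-yl (E)-3-[4-(allyloxy)-3-(4-formylphenoxy)phenyl]prop-2-enoate | O=Cc1ccc(Oc2cc(/C=C/C(=O)On3nnc4ccccc34)ccc2OCC=C)cc1 | intermediate (not isolated)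
18 | seco-aldehyde: N8-{(E)-3-[4-(allyloxy)-3-(4-formylphenoxy)phenyl]prop-2-enoyl}-N1-[(diethoxyphosphoryl)acetyl]-N4-Teoc-spermidine | CCOP(=O)(OCC)CC(=O)NCCCN(C(=O)OCC[Si](C)(C)C)CCCCNC(=O)/C=C/c1ccc(OCC=C)c(Oc2ccc(C=O)cc2)c1 | intermediate
19 | N4-Teoc, O-allyl 24-membered (E,E)-macrocycle | O=C1/C=C/c2ccc(OCC=C)c(c2)Oc2ccc(cc2)/C=C/C(=O)NCCCN(C(=O)OCC[Si](C)(C)C)CCCCN1 | intermediate
20 | N4-Teoc macrocyclic phenol | O=C1/C=C/c2ccc(O)c(c2)Oc2ccc(cc2)/C=C/C(=O)NCCCN(C(=O)OCC[Si](C)(C)C)CCCCN1 | intermediate
21 | N4-Teoc macrocyclic aryl hydrogen sulfate | O=C1/C=C/c2ccc(OS(=O)(=O)O)c(c2)Oc2ccc(cc2)/C=C/C(=O)NCCCN(C(=O)OCC[Si](C)(C)C)CCCCN1 | intermediate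
22 | CID124202369, macrocyclic (E,E)-bis-cinnamoyl spermidine aryl hydrogen sulfate | O=C1/C=C/c2ccc(OS(=O)(=O)O)c(c2)Oc2ccc(cc2)/C=C/C(=O)NCCCNCCCCN1 | target

## Step count and risks

Total step count: 14. Longest linear sequence: 10 steps (steps 5 to 14, from 8). The acid branch (steps 1 to 4) joins at step 10.

**Step 11 (key step).** Intermolecular olefination to dimers and oligomers may outrun the slow closure of a 24-membered ring, and lithium-bridged aggregation of the diamide may reduce solubility at the dilution required; some Z alkene may also form. Fallback: the same alkene is formed intermolecularly and the ring is closed at the N8 amide, setting out from 16 and 6 and returning at 19.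
- Amine 16 would be treated with ethyl trifluoroacetate to give the N8-trifluoroacetamide phosphonate F1.
- Olefination of F1 with aldehyde 6 (LiCl, DBU, MeCN, at normal concentration) would give the acyclic bis-cinnamoyl methyl ester F2.
- LiOH in aqueous THF/MeOH would cleave the methyl ester and the trifluoroacetamide together to give the seco amino acid F3.
- Macrolactamisation of F3 (EDC·HCl, HOBt, CH2Cl2/DMF, high dilution) would give 19.

**Step 10.** Condensation of the N8 amine with the ring B aldehyde may compete with acylation and hold back amine, and traces of base-promoted olefination between molecules may follow once both functions are in one compound. Fallback: the aldehyde is masked through the coupling, setting out from 6 and returning at 18.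
- Ester 6 would be converted with ethylene glycol and TsOH (toluene, water separator) into the 1,3-dioxolane ester F4.
- Saponification with LiOH and careful acidification to about pH 5 would give the dioxolane acid F5.
- EDC·HCl/HOBt coupling of F5 with 16 would give the acetal-protected seco amide F6.
- Pyridinium tosylate in wet acetone would release the aldehyde and give 18, with the allyl ether and Teoc left intact.

**Step 14.** Carbamate cleavage may be incomplete because the acidic sulfate consumes fluoride, sulfate may be lost during handling, and the zwitterion may prove hard to separate from tetrabutylammonium salts. Fallback: the sulfate is carried as a neutral diester and fluoride is avoided, setting out from 20 and returning at 22.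
- Phenol 20 would be treated with 2,2,2-trichloroethyl chlorosulfate, Et3N and DMAP in THF to give the aryl 2,2,2-trichloroethyl sulfate F7.
- Trifluoroacetic acid in CH2Cl2, to which such sulfate diesters are stable, would remove Teoc and give the N4 amine F8 as its trifluoroacetate salt.
- Zn dust and HCO2NH4 in MeOH would cleave the trichloroethyl group reductively and give 22.

**Step 7.** Partial hydrogenolysis of the benzyl carbamate on nickel, or condensation of the product amine with the intermediate imine to a secondary amine, may lower the yield. Fallback: the N1 nitrogen is introduced as a phthalimide and no reduction is used, setting out from 8 and returning at 12.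
- Amine 8 (in excess) would be alkylated with N-(3-bromopropyl)phthalimide (K2CO3, MeCN) to give the secondary amine F9.
- Teoc-OSu and Et3N would give the carbamate F10.
- Hydrazine hydrate in EtOH would cleave the phthalimide and give 12; Cbz and Teoc are stable to hydrazine.

## Further compounds

F1 | step 11 | 2-(trimethylsilyl)ethyl (3-{[(diethoxyphosphoryl)acetyl]amino}propyl){4-[(trifluoroacetyl)amino]butyl}carbamate | CCOP(=O)(OCC)CC(=O)NCCCN(C(=O)OCC[Si](C)(C)C)CCCCNC(=O)C(F)(F)F
F2 | step 11 | acyclic (E,E)-bis-cinnamoyl compound with ring A methyl ester, N4-Teoc and N8-trifluoroacetamide | COC(=O)/C=C/c1ccc(OCC=C)c(Oc2ccc(/C=C/C(=O)NCCCN(C(=O)OCC[Si](C)(C)C)CCCCNC(=O)C(F)(F)F)cc2)c1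
F3 | step 11 | seco amino acid with ring A cinnamic acid, free N8 amine and N4-Teoc | OC(=O)/C=C/c1ccc(OCC=C)c(Oc2ccc(/C=C/C(=O)NCCCN(C(=O)OCC[Si](C)(C)C)CCCCN)cc2)c1
F4 | step 10 | methyl (E)-3-{4-(allyloxy)-3-[4-(1,3-dioxolan-2-yl)phenoxy]phenyl}prop-2-enoate | COC(=O)/C=C/c1ccc(OCC=C)c(Oc2ccc(C3OCCO3)cc2)c1
F5 | step 10 | (E)-3-{4-(allyloxy)-3-[4-(1,3-dioxolan-2-yl)phenoxy]phenyl}prop-2-enoic acid | OC(=O)/C=C/c1ccc(OCC=C)c(Oc2ccc(C3OCCO3)cc2)c1
F6 | step 10 | dioxolane-protected seco amide (18 with the aldehyde as its 1,3-dioxolane) | CCOP(=O)(OCC)CC(=O)NCCCN(C(=O)OCC[Si](C)(C)C)CCCCNC(=O)/C=C/c1ccc(OCC=C)c(Oc2ccc(C3OCCO3)cc2)c1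
F7 | step 14 | N4-Teoc macrocyclic aryl 2,2,2-trichloroethyl sulfate | O=C1/C=C/c2ccc(OS(=O)(=O)OCC(Cl)(Cl)Cl)c(c2)Oc2ccc(cc2)/C=C/C(=O)NCCCN(C(=O)OCC[Si](C)(C)C)CCCCN1
F8 | step 14 | macrocyclic aryl 2,2,2-trichloroethyl sulfate with free N4 | O=C1/C=C/c2ccc(OS(=O)(=O)OCC(Cl)(Cl)Cl)c(c2)Oc2ccc(cc2)/C=C/C(=O)NCCCNCCCCN1
F9 | step 7 | benzyl [4-({3-(1,3-dioxoisoindolin-2-yl)propyl}amino)butyl]carbamate | O=C1c2ccccc2C(=O)N1CCCNCCCCNC(=O)OCc1ccccc1
F10 | step 7 | benzyl {4-[{3-(1,3-dioxoisoindolin-2-yl)propyl}{[2-(trimethylsilyl)ethoxy]carbonyl}amino]butyl}carbamate | O=C1c2ccccc2C(=O)N1CCCN(C(=O)OCC[Si](C)(C)C)CCCCNC(=O)OCc1ccccc1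
A1 | alternative 1 | 20-membered N4-acyl lactam with pendant 3-aminopropyl group and MOM-protected phenol | O=C1/C=C/c2ccc(OCOC)c(c2)Oc2ccc(cc2)/C=C/C(=O)N(CCCN)CCCCN1
A2 | alternative 1 | 24-membered macrocycle with free N4 and MOM-protected phenol | O=C1/C=C/c2ccc(OCOC)c(c2)Oc2ccc(cc2)/C=C/C(=O)NCCCNCCCCN1
A3 | alternative 2 | seco 4-hydroxybutyl amide with N-(2-nitrobenzenesulfonyl)aminopropyl amide | OCCCCNC(=O)/C=C/c1ccc(OCOC)c(c1)Oc1ccc(cc1)/C=C/C(=O)NCCCNS(=O)(=O)c1ccccc1[N+](=O)[O-]
A4 | alternative 2 | N4-nosyl, O-MOM 24-membered macrocycle | O=C1/C=C/c2ccc(OCOC)c(c2)Oc2ccc(cc2)/C=C/C(=O)NCCCN(S(=O)(=O)c2ccccc2[N+](=O)[O-])CCCCN1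
A5 | alternative 3 | N1,N8-bis[(E)-4-hydroxycinnamoyl]-N4-Teoc-spermidine | O=C(/C=C/c1ccc(O)cc1)NCCCN(C(=O)OCC[Si](C)(C)C)CCCCNC(=O)/C=C/c1ccc(O)cc1
A6 | alternative 3 | N4-Teoc macrocyclic diaryl ether with free ring A phenol (same structure as 20) | O=C1/C=C/c2ccc(O)c(c2)Oc2ccc(cc2)/C=C/C(=O)NCCCN(C(=O)OCC[Si](C)(C)C)CCCCN1
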